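**Retrosynthetic overview**
- Target ⇐ acetylation of the two secondary alcohols ⇐ syn-dihydroxylation of the (E)-C6=C7 alkene of the tetracyclic 4-ol.
- Oxepane (last ring) ⇐ tertiary C3–OH onto a C16 triflate; oxolane ⇐ one-pot hydroxyl-directed epoxidation of C2=C3 and transannular 5-exo opening by C9–OH in an unprotected (2Z,6E)-eunicelladiene triol, which sets C2 and C3.
- Ten-membered carbocycle ⇐ Ni/Cr closure of a (Z)-alkenyl iodide (C3) onto the C4 aldehyde, which sets C4.
- Cyclohexene ⇐ maleate-tethered intramolecular Diels–Alder of a 2-silyloxydiene made from (S)-β-methyl-γ-butyrolactone, which sets C1, C10 and C14 from C15; the C4–C8 chain is added by allyl sulfone acylation.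
- Ring order: cyclohexene → cyclodecadiene → oxolane → oxepane (both carbocycles before the two ether bridges).

Assumption: (S)-4-methyldihydrofuran-2(3H)-one is bought as the single enantiomer; locants C1–C16 follow eunicellane numbering (C1/C10 ring fusion, C2–O–C9 and C3–O–C16 ethers, C13 ketone), in which the target is 1S,2R,3R,4S,6S,7S,9R,10R,14S,15S; the SMILES strings are authoritative for configuration.

**Route**

Step 1
Reactants: 1 ethyl 3,3-diethoxypropanoate
Product: 2 3,3-diethoxypropanal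
Conditions: iBu2AlH (1.05 equiv), CH2Cl2, −78 °C; aqueous work-up
Reagents that add atoms: none
Why: Partial ester reduction; the aluminium hemiacetal is stable at −78 °C and releases the aldehyde only on work-up; no stereocentre.

Step 2
Reactants: 2 3,3-diethoxypropanal; 3 isopropenylmagnesium bromide
Product: 5 (±)-5,5-diethoxy-2-methylpent-1-en-3-yl methyl carbonate, via bromomagnesium alkoxide 4 (not isolated)
Conditions: THF, −78→0 °C; then ClCO2Me, 0→23 °C
Reagents that add atoms: methyl chloroformate COC(=O)Cl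
Why: Grignard 1,2-addition followed by in situ O-acylation of the alkoxide; the carbinol centre is left racemic because step 3 destroys it.

Step 3
Reactants: 5 (±)-5,5-diethoxy-2-methylpent-1-en-3-yl methyl carbonate
Product: 6 [(2E)-5,5-diethoxy-2-methylpent-2-en-1-yl]sulfonylbenzene
Conditions: PhSO2Na, Pd(PPh3)4 (3 mol %), THF/MeOH, 40 °C
Reagents that add atoms: sodium benzenesulfinate [Na+].[O-]S(=O)c1ccccc1
Why: Tsuji–Trost allylic sulfonylation; sulfinate attacks the unsubstituted terminus of the π-allyl complex and reversibility funnels material to the primary sulfone with the more stable E trisubstituted alkene.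

Step 4
Reactants: 7 (S)-4-methyldihydrofuran-2(3H)-one; 8 (E)-1-bromoprop-1-ene
Product: 10 (S,E)-7-hydroxy-6-methylhept-2-en-4-one, via (E)-prop-1-enyllithium 9 (not isolated)
Conditions: 8, tBuLi (2 equiv), Et2O, −78 °C; then 7, THF, −78 °C; AcOH quench at −78 °C
Reagents that add atoms: none
Why: Br–Li exchange with retention of alkene geometry, then acyl substitution of the lactone; the lithium lactolate survives at −78 °C so only one alkenyl group adds, and C15 comes unchanged from the chiral pool.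

Step 5
Reactants: 10 (S,E)-7-hydroxy-6-methylhept-2-en-4-one; 11 maleic anhydride
Product: 15 (4S,4aS,7S,8S,8aR)-4,7-dimethyl-1-oxo-5-[(triisopropylsilyl)oxy]-3,4,4a,7,8,8a-hexahydro-1H-isochromene-8-carboxylic acid, via maleate half-ester 12 (not isolated), via bis-silyl triene 13 (not isolated), via silyl ester cycloadduct 14 (not isolated)
Conditions: 11, Et3N, CH2Cl2, 0→23 °C; then Et3N, TIPSOTf (2.2 equiv), 0 °C; filter, PhMe, BHT, 120 °C; then aq. NaHCO3/THF, citric acid
Reagents that add atoms: triisopropylsilyl trifluoromethanesulfonate CC(C)[Si](C(C)C)(C(C)C)OS(=O)(=O)C(F)(F)F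
Why: Anhydride opening gives the (Z)-maleate, soft enolisation gives the (Z)-2-silyloxydiene, and the ester-tethered intramolecular Diels–Alder (endo, cis dienophile) gives the all-cis cyclohexene; the tether delivers the dienophile to the C16 face of the A(1,3)-minimised rotamer (H15 eclipsing the enol ether), so C14, C1 and C10 are set from C15 (C11 is erased in step 11).

Step 6
Reactants: 15 lactone acid (as named in step 5); 6 [(2E)-5,5-diethoxy-2-methylpent-2-en-1-yl]sulfonylbenzene
Product: 18 β-keto sulfone (3E)-6,6-diethoxy-3-methyl-2-(phenylsulfonyl)-1-[lactone core of 15 attached through C8]hex-3-en-1-one, via lithiated sulfone 16 (not isolated), via acid chloride 17 (not isolated)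
Conditions: 6, nBuLi, THF, −78 °C (2.2 equiv of 16); 15, 1-chloro-N,N,2-trimethylprop-1-en-1-amine, CH2Cl2, 0 °C; add 17 to 16 at −78 °C
Reagents that add atoms: 1-chloro-N,N,2-trimethylprop-1-en-1-amine CC(C)=C(Cl)N(C)C
Why: Claisen-type C-acylation of the α-sulfonyl allyl anion at its α-carbon by the acid chloride (much more electrophilic than the δ-lactone at −78 °C) forms C8–C9 with the E alkene already in place; the product sits as its C8 enolate (second equivalent of 16, returned as 6), which protects the C10 centre, and C8 is an inconsequential epimer mixture.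

Step 7
Reactants: 18 β-keto sulfone
Product: 19 β,γ-unsaturated ketone (3E)-6,6-diethoxy-3-methyl-1-[lactone core of 15]hex-3-en-1-one
Conditions: SmI2 (2.5 equiv), THF/MeOH, −78 °C
Reagents that add atoms: none
Why: Single-electron reductive desulfonylation of the α-sulfonyl ketone gives a samarium dienolate that is protonated kinetically at C8, so the alkene keeps its position and E geometry; no stereocentre is touched.

Step 8
Reactants: 19 β,γ-unsaturated ketone
Product: 20 (9R)-alcohol (1R,3E)-6,6-diethoxy-1-[lactone core of 15]-3-methylhex-3-en-1-ol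
Conditions: (S)-2-methyl-CBS-oxazaborolidine (0.5 equiv), catecholborane, PhMe, −78 °C
Reagents that add atoms: none
Why: Corey–Bakshi–Shibata reduction under reagent control, with the branched ring carbon C10 as the large group and the C8 methylene as the small one, gives the 9R carbinol; catecholborane at −78 °C spares the lactone, silyl enol ether and alkenes.

Step 9
Reactants: 20 (9R)-alcohol
Product: 21 lactol (1-hydroxy-isochromane form of 20; anomer mixture)
Conditions: iBu2AlH (2.5 equiv), CH2Cl2, −78 °C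
Reagents that add atoms: none
Why: Partial reduction of the δ-lactone to the lactol through the low-temperature-stable aluminium acetal; an acyl-migrated lactone on O9, if any formed, gives a lactol that converges in step 10.

Step 10
Reactants: 21 lactol
Product: 22 (Z)-alkenyl iodide diol: 5-silyloxy-cyclohexene bearing all-cis at C10 the (1R,3E)-6,6-diethoxy-1-hydroxy-3-methylhex-3-enyl chain, at C11 methyl, at C1 a (Z)-2-iodoprop-1-enyl group and at C14 a (2S)-1-hydroxypropan-2-yl group
Conditions: Ph3PEtI, nBuLi, THF; I2, −78 °C; NaN(SiMe3)2, −20 °C; then 21, −78→−20 °C (4 equiv ylide)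
Reagents that add atoms: ethyltriphenylphosphonium iodide CC[P+](c1ccccc1)(c1ccccc1)c1ccccc1.[I-]; iodine II
Why: Stork–Zhao iodo-olefination (Wittig) on the open hydroxy-aldehyde form of the lactol gives the (Z)-2-iodoalkene (C1 cis to I) through the kinetic cis-oxaphosphetane and frees O16; excess ylide absorbs the two OH groups.

Step 11
Reactants: 22 (Z)-alkenyl iodide diol
Product: 24 enone aldehyde: 3-methylcyclohex-2-enone (C13=O, C11=C12) carrying the same C10, C1 and C14 substituents as 22 but with a free C4 aldehyde, via enone acetal 23 (not isolated)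
Conditions: DDQ (1.3 equiv), 2,4,6-collidine, CH2Cl2, 0→23 °C; filter; then PPTS, acetone/H2O 10:1, 40 °C
Reagents that add atoms: water O
Why: DDQ abstracts the allylic C11 hydride of the silyl enol ether (a palladium-free Saegusa-type dehydrogenation that spares the alkenyl iodide) to give the C11=C12 enone and erase C11, then mild acid hydrolyses the acetal to the β,γ-unsaturated aldehyde; the enone is unmasked only here so that the C14 α-centre never meets base.

Step 12
Reactants: 24 enone aldehyde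
Product: 25 (1S,2Z,4S,6E,9R,10R,14R,15S)-4,9,16-trihydroxyeunicella-2,6,11-trien-13-one
Conditions: CrCl2 (10 equiv), NiCl2 (2 mol %), DMSO/THF 3:1, 2 mM, 23 °C
Reagents that add atoms: none
Why: Nozaki–Hiyama–Kishi macrocyclisation; the alkenylchromium adds only to the aldehyde, with retention of the Z geometry and tolerance of free alcohols and the enone, closing the ten-membered carbocycle, and the C4 carbinol (4S needed) is set by the macrocyclic transition state.

Step 13
Reactants: 25 macrocyclic triol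
Product: 27 (1S,2R,3R,4S,6E,9R,10R,14S,15S)-3,4,16-trihydroxy-2,9-epoxyeunicella-6,11-dien-13-one, via epoxy triol 26 (not isolated)
Conditions: VO(acac)2 (5 mol %), tBuOOH (1.1 equiv), CH2Cl2, 0 °C; then Ti(OiPr)4 (1.5 equiv), 23 °C
Reagents that add atoms: tert-butyl hydroperoxide CC(C)(C)OO
Why: Hydroxyl-directed epoxidation of the allylic alcohol occurs syn to O4 in the A(1,3)-minimised conformer (threo) and spares the homoallylic C6=C7 and the enone; the titanium-bound epoxy alcohol is then opened at the distal carbon C2 by the transannular C9 oxygen (5-exo-tet, inversion), so the Z geometry with 4S and 9R fixes 2R and 3R.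

Step 14
Reactants: 27 oxolane triol
Product: 29 (1S,2R,3R,4S,6E,9R,10R,14S,15S)-4-hydroxy-2,9:3,16-diepoxyeunicella-6,11-dien-13-one, via primary triflate 28 (not isolated)
Conditions: Tf2O (1.1 equiv), 2,6-lutidine, CH2Cl2, −78→0 °C
Reagents that add atoms: trifluoromethanesulfonic anhydride O=S(=O)(OS(=O)(=O)C(F)(F)F)C(F)(F)F
Why: Selective triflation of the only primary alcohol and intramolecular Williamson-type displacement by the tertiary C3–OH (7-exo-tet) close the oxepane; C3 keeps its configuration because its C–O bond is not broken.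

Step 15
Reactants: 29 tetracyclic 4-ol
Product: 30 (1S,2R,3R,4S,6S,7S,9R,10R,14S,15S)-4,6,7-trihydroxy-2,9:3,16-diepoxyeunicell-11-en-13-one
Conditions: OsO4 (5 mol %), NMO, acetone/H2O 5:1, 0 °C
Reagents that add atoms: N-methylmorpholine N-oxide C[N+]1([O-])CCOCC1; water O
Why: Upjohn syn-dihydroxylation of the strained, electron-rich (E)-C6=C7 alkene in preference to the enone; syn addition to the E alkene gives the required C6/C7 relative configuration, and attack on the outer π-face of the bridged oxonene (inner face taken to be blocked by the oxolane bridge) is expected to give 6S,7S.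

Step 16
Reactants: 30 triol
Product: 31 (1S,2R,3R,4S,6S,7S,9R,10R,14S,15S)-4,6-diacetoxy-7-hydroxy-2,9:3,16-diepoxyeunicell-11-en-13-one (CNP0212231.3)
Conditions: Ac2O, pyridine, DMAP (cat.), CH2Cl2, 0→23 °C
Reagents that add atoms: acetic anhydride CC(=O)OC(C)=O
Why: DMAP-catalysed acetylation esterifies the two secondary alcohols (C4, C6) while the tertiary C7–OH stays free; no stereocentre is affected.

**Compound list**

1 | ethyl 3,3-diethoxypropanoate | CCOC(=O)CC(OCC)OCC | starting material
2 | 3,3-diethoxypropanal | CCOC(CC=O)OCC | intermediate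
3 | isopropenylmagnesium bromide | CC(=C)[Mg]Br | starting material
4 | bromomagnesium 5,5-diethoxy-2-methylpent-1-en-3-olate (racemic) | CCOC(CC(O[Mg]Br)C(C)=C)OCC | intermediate
5 | (±)-5,5-diethoxy-2-methylpent-1-en-3-yl methyl carbonate | CCOC(CC(OC(=O)OC)C(C)=C)OCC | intermediate
6 | [(2E)-5,5-diethoxy-2-methylpent-2-en-1-yl]sulfonylbenzene | CCOC(OCC)C/C=C(\C)CS(=O)(=O)c1ccccc1 | intermediate
7 | (S)-4-methyldihydrofuran-2(3H)-one | O=C1C[C@H](C)CO1 | starting material
8 | (E)-1-bromoprop-1-ene | C/C=C/Br | starting material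
9 | (E)-prop-1-enyllithium | C/C=C/[Li] | intermediate
10 | (S,E)-7-hydroxy-6-methylhept-2-en-4-one | C/C=C/C(=O)C[C@H](C)CO | intermediate
11 | maleic anhydride | O=C1OC(=O)C=C1 | starting material
12 | (2Z)-4-{[(2S,5E)-2-methyl-4-oxohept-5-en-1-yl]oxy}-4-oxobut-2-enoic acid | C/C=C/C(=O)C[C@H](C)COC(=O)/C=C\C(=O)O | intermediate
13 | triisopropylsilyl (2Z)-4-({(2S,3Z,5E)-2-methyl-4-[(triisopropylsilyl)oxy]hepta-3,5-dien-1-yl}oxy)-4-oxobut-2-enoate | C/C=C/C(O[Si](C(C)C)(C(C)C)C(C)C)=C/[C@H](C)COC(=O)/C=C\C(=O)O[Si](C(C)C)(C(C)C)C(C)C | intermediate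
14 | triisopropylsilyl ester of acid 15 | CC(C)[Si](C(C)C)(C(C)C)OC(=O)[C@H]1[C@@H](C)C=C(O[Si](C(C)C)(C(C)C)C(C)C)[C@H]2[C@H](C)COC(=O)[C@@H]12 | intermediate
15 | (4S,4aS,7S,8S,8aR)-4,7-dimethyl-1-oxo-5-[(triisopropylsilyl)oxy]-3,4,4a,7,8,8a-hexahydro-1H-isochromene-8-carboxylic acid (cis-fused δ-lactone; substituents at C1, C10, C11, C14 all cis) | OC(=O)[C@H]1[C@@H](C)C=C(O[Si](C(C)C)(C(C)C)C(C)C)[C@H]2[C@H](C)COC(=O)[C@@H]12 | intermediate
16 | [(2E)-5,5-diethoxy-1-lithio-2-methylpent-2-en-1-yl]sulfonylbenzene | CCOC(OCC)C/C=C(\C)C([Li])S(=O)(=O)c1ccccc1 | intermediate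
17 | acid chloride of 15 | ClC(=O)[C@H]1[C@@H](C)C=C(O[Si](C(C)C)(C(C)C)C(C)C)[C@H]2[C@H](C)COC(=O)[C@@H]12 | intermediate
18 | β-keto sulfone: 15 with CO2H replaced by C(=O)CH(SO2Ph)C(CH3)=CHCH2CH(OEt)2 (E; C8 epimers) | CCOC(OCC)C/C=C(\C)C(C(=O)[C@H]1[C@@H](C)C=C(O[Si](C(C)C)(C(C)C)C(C)C)[C@H]2[C@H](C)COC(=O)[C@@H]12)S(=O)(=O)c1ccccc1 | intermediate
19 | ketone: 15 with CO2H replaced by C(=O)CH2C(CH3)=CHCH2CH(OEt)2 (E) | CCOC(OCC)C/C=C(\C)CC(=O)[C@H]1[C@@H](C)C=C(O[Si](C(C)C)(C(C)C)C(C)C)[C@H]2[C@H](C)COC(=O)[C@@H]12 | intermediate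
20 | (9R)-alcohol: 19 with the C9 ketone reduced to the R carbinol | CCOC(OCC)C/C=C(\C)C[C@@H](O)[C@H]1[C@@H](C)C=C(O[Si](C(C)C)(C(C)C)C(C)C)[C@H]2[C@H](C)COC(=O)[C@@H]12 | intermediate
21 | lactol of 20 (C2 hemiacetal, anomer mixture) | CCOC(OCC)C/C=C(\C)C[C@@H](O)[C@H]1[C@@H](C)C=C(O[Si](C(C)C)(C(C)C)C(C)C)[C@H]2[C@H](C)COC(O)[C@@H]12 | intermediate
22 | (Z)-alkenyl iodide diol: TIPS enol ether cyclohexene with all-cis C10 chain [(1R,3E)-6,6-diethoxy-1-hydroxy-3-methylhex-3-enyl], C11 methyl, C1 (Z)-2-iodoprop-1-enyl and C14 (2S)-1-hydroxypropan-2-yl | CCOC(OCC)C/C=C(\C)C[C@@H](O)[C@H]1[C@@H](C)C=C(O[Si](C(C)C)(C(C)C)C(C)C)[C@@H]([C@H](C)CO)[C@H]1/C=C(\I)C | intermediate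
23 | enone acetal: 22 with the silyl enol ether converted to the C11=C12–C13=O enone | CCOC(OCC)C/C=C(\C)C[C@@H](O)[C@H]1C(C)=CC(=O)[C@@H]([C@H](C)CO)[C@H]1/C=C(\I)C | intermediate
24 | enone aldehyde: 23 with the diethyl acetal hydrolysed to the C4 aldehyde | O=CC/C=C(\C)C[C@@H](O)[C@H]1C(C)=CC(=O)[C@@H]([C@H](C)CO)[C@H]1/C=C(\I)C | intermediate
25 | (1S,2Z,4S,6E,9R,10R,14R,15S)-4,9,16-trihydroxyeunicella-2,6,11-trien-13-one | O[C@H]1C/C=C(\C)C[C@@H](O)[C@H]2C(C)=CC(=O)[C@@H]([C@H](C)CO)[C@H]2/C=C\1C | intermediate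
26 | (2S,3R)-2,3-epoxide of 25 (epoxide threo to the 4-OH) | O[C@H]1C/C=C(\C)C[C@@H](O)[C@H]2C(C)=CC(=O)[C@@H]([C@H](C)CO)[C@H]2[C@@H]3O[C@]13C | intermediate
27 | (1S,2R,3R,4S,6E,9R,10R,14S,15S)-3,4,16-trihydroxy-2,9-epoxyeunicella-6,11-dien-13-one | O[C@H]1C/C=C(\C)C[C@H]2O[C@@H]([C@]1(C)O)[C@@H]3[C@H]([C@H](C)CO)C(=O)C=C(C)[C@@H]32 | intermediate
28 | 16-O-triflate of 27 | O[C@H]1C/C=C(\C)C[C@H]2O[C@@H]([C@]1(C)O)[C@@H]3[C@H]([C@H](C)COS(=O)(=O)C(F)(F)F)C(=O)C=C(C)[C@@H]32 | intermediate
29 | (1S,2R,3R,4S,6E,9R,10R,14S,15S)-4-hydroxy-2,9:3,16-diepoxyeunicella-6,11-dien-13-one | O[C@H]1C/C=C(\C)C[C@H]2O[C@@H]3[C@@H]4[C@@H](C(=O)C=C(C)[C@@H]42)[C@H](C)CO[C@]13C | intermediate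
30 | (1S,2R,3R,4S,6S,7S,9R,10R,14S,15S)-4,6,7-trihydroxy-2,9:3,16-diepoxyeunicell-11-en-13-one | O[C@H]1C[C@H](O)[C@@](C)(O)C[C@H]2O[C@@H]3[C@@H]4[C@@H](C(=O)C=C(C)[C@@H]42)[C@H](C)CO[C@]13C | intermediate
31 | (1S,2R,3R,4S,6S,7S,9R,10R,14S,15S)-4,6-diacetoxy-7-hydroxy-2,9:3,16-diepoxyeunicell-11-en-13-one (CNP0212231.3) | CC(=O)O[C@H]1C[C@H](OC(C)=O)[C@@](C)(O)C[C@H]2O[C@@H]3[C@@H]4[C@@H](C(=O)C=C(C)[C@@H]42)[C@H](C)CO[C@]13C | target

**Step count and risks**

Total steps: 16. Longest linear sequence: 14 (steps 1–3 and then 6–16, from ethyl 3,3-diethoxypropanoate 1). The two-step branch from lactone 7 (steps 4–5) joins it at step 6.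

Steps most likely to fail:

Step 12 (ring closure and C4 configuration). The medium-ring closure may be low-yielding and the sense of induction at C4 cannot be predicted; only the 4S carbinol directs the epoxidation of step 13 correctly. The fallback sets out from 24 and stops trying to steer the addition. The closure is run as before. The (4R)-epimer F1, alone or mixed with 25, is oxidised with MnO2, which touches only the allylic alcohol, to the macrocyclic dienone F2. The C4 ketone, less hindered than the C13 ketone, is then reduced under reagent control with (R)-2-methyl-CBS-oxazaborolidine and catecholborane at −78 °C. This comes back to the route at 25.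

Step 13 (epoxidation and transannular opening). O16 can compete with O9 for C2 through a six-membered ring, and the homoallylic C6=C7 alkene can be epoxidised. The fallback sets out from 25 and turns O16 from a nucleophile into the electrophile before the epoxide is made. 2,4,6-Triisopropylbenzenesulfonyl chloride in pyridine sulfonylates only the primary alcohol to give the primary sulfonate F3. VO(acac)2/tBuOOH gives the epoxy sulfonate F4. Ti(OiPr)4 opens it at C2 with the C9 oxygen to give the oxolane sulfonate F5. NaH in THF at 0 °C then lets the C3 alkoxide displace the sulfonate. Both ether rings are closed in the same order and the route is rejoined at 29, so step 14 is not needed.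

Step 14 (oxepane closure). Triflation of the secondary C4–OH or loss of triflate to an isopropenyl group can compete. The fallback sets out from 27 and replaces alkylation by reductive etherification. TEMPO/PhI(OAc)2 oxidises the primary alcohol selectively to the hydroxy aldehyde F6. F6 closes onto the tertiary C3–OH as the seven-membered lactol F7. Et3SiH/BF3·OEt2 at −78 °C reduces the derived oxocarbenium ion and returns 29.

**Further compounds**

F1 | step 12 | (4R)-epimer of 25 | O[C@@H]1C/C=C(\C)C[C@@H](O)[C@H]2C(C)=CC(=O)[C@@H]([C@H](C)CO)[C@H]2/C=C\1C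
F2 | step 12 | (2Z,6E)-9,16-dihydroxyeunicella-2,6,11-triene-4,13-dione | O=C1C/C=C(\C)C[C@@H](O)[C@H]2C(C)=CC(=O)[C@@H]([C@H](C)CO)[C@H]2/C=C\1C
F3 | step 13 | 16-O-(2,4,6-triisopropylbenzenesulfonyl) derivative of 25 | O[C@H]1C/C=C(\C)C[C@@H](O)[C@H]2C(C)=CC(=O)[C@@H]([C@H](C)COS(=O)(=O)c3c(C(C)C)cc(C(C)C)cc3C(C)C)[C@H]2/C=C\1C
F4 | step 13 | (2S,3R)-2,3-epoxide of F3 | O[C@H]1C/C=C(\C)C[C@@H](O)[C@H]2C(C)=CC(=O)[C@@H]([C@H](C)COS(=O)(=O)c3c(C(C)C)cc(C(C)C)cc3C(C)C)[C@H]2[C@@H]3O[C@]13C
F5 | step 13 | 16-O-(2,4,6-triisopropylbenzenesulfonyl) derivative of 27 | O[C@H]1C/C=C(\C)C[C@H]2O[C@@H]([C@]1(C)O)[C@@H]3[C@H]([C@H](C)COS(=O)(=O)c4c(C(C)C)cc(C(C)C)cc4C(C)C)C(=O)C=C(C)[C@@H]32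
F6 | step 14 | 16-aldehyde of 27 (3,4-dihydroxy-13,16-dioxo-2,9-epoxyeunicella-6,11-diene) | O[C@H]1C/C=C(\C)C[C@H]2O[C@@H]([C@]1(C)O)[C@@H]3[C@H]([C@H](C)C=O)C(=O)C=C(C)[C@@H]32
F7 | step 14 | 16-hydroxy derivative (lactol, anomer mixture) of 29 | O[C@H]1C/C=C(\C)C[C@H]2O[C@@H]3[C@@H]4[C@@H](C(=O)C=C(C)[C@@H]42)[C@H](C)C(O)O[C@]13C
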